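**Plan**

Numbering: C1 = CH2OH, chain C2–C12, ring C13–C18 (C15 = ketone carbon, C18 = tertiary carbinol carbon).
Disconnections: C2–C3 (aldol), C4–C5 (allylation), C10–C11 (sp3–sp3 coupling) and, on the ring, C13–C12, C13–CH3, C14–ethyl and C18–CH3; the remaining C5–C10 piece is traced back to a cyclohexene by reconnecting C5 to C10.
Enabling feature: C6 and C9 each carry a methyl group and are separated only by C7–C8, so C5–C10 is a masked meso-2,5-dimethylhexane-1,6-diol. This is the ozonolysis product of the ring C5–C6–C7–C8–C9–C10 of cis-3,6-dimethylcyclohexene, which a [4+2] addition of ethylene (C7, C8) to (E,E)-hexa-2,4-diene builds through C6–C7 and C8–C9.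
Forward order: the temporary cyclohexene is made and cleaved, its ends are told apart by a lipase, and C4/C3 are added by allylboration. Ring C13–C18 is taken ready-made from a quinone monoketal and substituted (ethyl, methyl, allyl, methyl). The halves are joined at C10–C11 by a copper-catalysed Grignard/tosylate coupling; an auxiliary-controlled aldol adds C1–C2 with the ethyl branch; acid unmasks the enone.
Stereochemistry: C6/C9 relative from the suprafacial cycloaddition of the E,E-diene, absolute from the lipase; C5 from the Ipc2B–allyl reagent; C14 from a Cu/phosphoramidite conjugate addition; C13 and C18 from C14 by substrate control; C2/C3 from the oxazolidinone.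

Key step: step 1

Remark (lipase): Pseudomonas lipases are taken to acylate the (S)-configured CH(CH3)CH2OH terminus, as they do with 2-methylalkan-1-ols; hydrolysis of the diacetate with a lipase picked from a panel for the purpose would give the opposite monoacetate.
Remark (ligand): the ligand enantiomer is the one that gives (5R)-13; by analogy with cyclohex-2-enone this should be the (S,R,R)-phosphoramidite, otherwise its mirror image is used.
Remark (in-flask species): a species is numbered when a second reagent is added to it in the same flask for the next bond-forming or bond-cleaving event; metal alkoxides and borinates that are only released on work-up are not counted.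

**Route**

Step 1
Reactants: 1 (2E,4E)-hexa-2,4-diene; 2 ethylene
Product: 3 cis-3,6-dimethylcyclohex-1-ene (meso, 3R,6S)
Conditions: ethylene (large excess, ca. 200–300 bar), hydroquinone (cat.), neat, 180 °C, steel autoclave
Reagents that add atoms: none
Why: The s-cis conformer of the E,E-diene and ethylene combine in a concerted, thermally allowed [π4s+π2s] cycloaddition that forms C6–C7 and C8–C9 at once and turns the central diene bond into the C5=C10 olefin. The closest known reaction type is the thermal Diels–Alder reaction of ethylene with butadiene and alkyl-substituted dienes under heat and pressure. The six-membered ring closes intermolecularly by both σ-bonds in one step, and because both partners are symmetric there is no regiochemical or endo/exo question. C6 and C9 are created together; their cis relation follows from the E,E geometry (both methyl groups outside in the s-cis diene) and suprafacial bonding on the diene, and since the product is meso no absolute control is needed. The step needs stereospecificity and [4+2] addition in preference to diene dimerisation; geometrically pure E,E-diene (the E,Z isomer reaches s-cis far less readily), a large excess of ethylene and a radical inhibitor should secure both.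

Step 2
Reactants: 3 cis-3,6-dimethylcyclohex-1-ene
Product: 5 meso-(2R,5S)-2,5-dimethylhexane-1,6-diol, via secondary ozonide 4 (not isolated)
Conditions: O3, CH2Cl2, −78 °C; then NaBH4, MeOH, −78 °C → rt
Reagents that add atoms: ozone, [O-][O+]=O
Why: Criegee ozonolysis of the only olefin followed by hydride reduction of the ozonide should give the 1,6-diol without ever freeing the epimerisable α-branched dialdehyde, so the cis (meso) relation of C6/C9 is kept.

Step 3
Reactants: 5 meso-2,5-dimethylhexane-1,6-diol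
Product: 6 (2S,5R)-6-hydroxy-2,5-dimethylhexyl acetate (acetate on the C10 oxygen, free hydroxyl on C5)
Conditions: lipase AK (Pseudomonas fluorescens), vinyl acetate, t-BuOMe, rt, run slightly past mono-acylation
Reagents that add atoms: vinyl acetate, CC(=O)OC=C
Why: Lipase-catalysed irreversible transesterification should acylate the (S)-configured hydroxymethyl end (C10) selectively and so supply the absolute configuration of C6/C9; the minor enantiomer is removed as diacetate by the second acylation.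

Step 4
Reactants: 6 (2S,5R)-6-hydroxy-2,5-dimethylhexyl acetate
Product: 7 (2S,5R)-2,5-dimethyl-6-oxohexyl acetate
Conditions: TEMPO (cat.), PhI(OAc)2, CH2Cl2, rt
Reagents that add atoms: none
Why: The oxoammonium (TEMPO/PhI(OAc)2) oxidation should stop at the aldehyde under non-basic conditions, so the acetate and the α-methyl centre C6 stay intact.

Step 5
Reactants: 7 (2S,5R)-2,5-dimethyl-6-oxohexyl acetate
Product: 8 (2S,5R,6S)-6-hydroxy-2,5-dimethylnon-8-en-1-yl acetate
Conditions: (−)-Ipc2B(allyl) (salt-free, pentane), Et2O, −78 °C; then NaBO3·4H2O, THF/H2O, rt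
Reagents that add atoms: (−)-B-allyldiisopinocampheylborane, C=CCB([C@@H]1C[C@@H]2C[C@H]([C@H]1C)C2(C)C)[C@@H]1C[C@@H]2C[C@H]([C@H]1C)C2(C)C
Why: Brown allylboration through a closed chair transition state should deliver allyl to the Si face and set C5 as S (5,6-anti), with reagent control overriding the modest Felkin bias of the α-methyl aldehyde; the acetate is inert at −78 °C.

Step 6
Reactants: 8 (2S,5R,6S)-6-hydroxy-2,5-dimethylnon-8-en-1-yl acetate
Product: 9 (2S,5R,6S)-6-[(tert-butyldimethylsilyl)oxy]-2,5-dimethylnon-8-en-1-yl acetate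
Conditions: TBSOTf, 2,6-lutidine, CH2Cl2, −78 → 0 °C
Reagents that add atoms: tert-butyldimethylsilyl trifluoromethanesulfonate, CC(C)(C)[Si](C)(C)OS(=O)(=O)C(F)(F)F
Why: Silyl triflate silylation of the hindered secondary alcohol gives an ether that is stable to base, Grignard formation and the later aldol.

Step 7
Reactants: 9 (2S,5R,6S)-6-[(tert-butyldimethylsilyl)oxy]-2,5-dimethylnon-8-en-1-yl acetate
Product: 10 (2S,5R,6S)-6-[(tert-butyldimethylsilyl)oxy]-2,5-dimethylnon-8-en-1-ol
Conditions: K2CO3, MeOH, rt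
Reagents that add atoms: none
Why: Base-catalysed transesterification removes the acetate while the secondary TBS ether is untouched.

Step 8
Reactants: 10 (2S,5R,6S)-6-[(tert-butyldimethylsilyl)oxy]-2,5-dimethylnon-8-en-1-ol
Product: 11 {[(4S,5R,8S)-9-bromo-5,8-dimethylnon-1-en-4-yl]oxy}(tert-butyl)dimethylsilane
Conditions: CBr4, PPh3, CH2Cl2, 0 °C
Reagents that add atoms: carbon tetrabromide, BrC(Br)(Br)Br
Why: The Appel reaction converts the primary alcohol at C10 into the bromide by SN2 at a CH2 group, so C9 is not affected.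

Step 9
Reactants: 12 4,4-dimethoxycyclohexa-2,5-dien-1-one
Product: 13 (5R)-5-ethyl-4,4-dimethoxycyclohex-2-en-1-one
Conditions: Et2Zn, Cu(OTf)2 (2 mol %), (S,R,R)-BINOL/bis(1-phenylethyl)amine phosphoramidite (4 mol %), toluene, −25 °C; aq. NH4Cl, chromatography on Et3N-deactivated silica
Reagents that add atoms: diethylzinc, CC[Zn]CC
Why: Copper/phosphoramidite-catalysed asymmetric conjugate addition, a known reaction of quinone monoketals, sets C14 under ligand control; the zinc dienolate formed cannot add a second time, so the C16=C17 olefin of the target is retained.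

Step 10
Reactants: 13 (5R)-5-ethyl-4,4-dimethoxycyclohex-2-en-1-one
Product: 15 (5R,6R)-5-ethyl-4,4-dimethoxy-6-methylcyclohex-2-en-1-one (trans, major epimer), via lithium dienolate 14 (not isolated)
Conditions: LDA, THF, −78 °C; MeI, −78 → −20 °C
Reagents that add atoms: iodomethane, CI
Why: Kinetic α′-deprotonation gives the cross-conjugated enolate, the only one possible because C15 bears no hydrogen, and SN2 methylation installs the C13 methyl; the configuration at C13 is irrelevant because the centre is enolised again in step 11.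

Step 11
Reactants: 15 (5R,6R)-5-ethyl-4,4-dimethoxy-6-methylcyclohex-2-en-1-one
Product: 17 (5R,6R)-5-ethyl-4,4-dimethoxy-6-methyl-6-(prop-2-en-1-yl)cyclohex-2-en-1-one, via lithium dienolate 16 (not isolated)
Conditions: LDA, THF/DMPU, −78 °C; allyl bromide, −78 → 0 °C
Reagents that add atoms: allyl bromide, C=CCBr
Why: In the tetrasubstituted enolate the C14 ethyl group sits pseudoaxial (A1,2 strain with the C13 methyl), so allyl bromide should attack the opposite face under stereoelectronic control and give the quaternary C13 with allyl trans and methyl cis to ethyl, as known for 2-methyl-3-alkylcyclohexanone enolates.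

Step 12
Reactants: 17 (5R,6R)-5-ethyl-4,4-dimethoxy-6-methyl-6-(prop-2-en-1-yl)cyclohex-2-en-1-one
Product: 19 triethyl{[(1R,5R,6R)-5-ethyl-4,4-dimethoxy-1,6-dimethyl-6-(prop-2-en-1-yl)cyclohex-2-en-1-yl]oxy}silane, via lithium alkoxide 18 (not isolated)
Conditions: MeLi, THF, −78 °C; then 2,6-lutidine, TESOTf, −78 → 0 °C
Reagents that add atoms: methyllithium, [Li]C; triethylsilyl trifluoromethanesulfonate, CC[Si](CC)(CC)OS(=O)(=O)C(F)(F)F
Why: 1,2-Addition of methyllithium to the non-enolisable enone carbonyl should occur anti to the C14 ethyl group, placing the C18 oxygen cis to the C13 methyl, and O-silylation of the alkoxide in the same flask masks the tertiary alcohol before a leaving group is built on C11.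

Step 13
Reactants: 19 triethyl{[(1R,5R,6R)-5-ethyl-4,4-dimethoxy-1,6-dimethyl-6-(prop-2-en-1-yl)cyclohex-2-en-1-yl]oxy}silane
Product: 21 2-[(1R,2R,6R)-6-ethyl-5,5-dimethoxy-1,2-dimethyl-2-(triethylsilyloxy)cyclohex-3-en-1-yl]acetaldehyde, via vicinal diol 20 (not isolated)
Conditions: OsO4 (cat.), NaIO4, 2,6-lutidine, dioxane/H2O, rt
Reagents that add atoms: osmium tetroxide (catalytic oxygen carrier), O=[Os](=O)(=O)=O; sodium periodate, [Na+].[O-]I(=O)(=O)=O
Why: In this Lemieux–Johnson cleavage the monosubstituted allyl olefin should be dihydroxylated far faster than the ring olefin, which is flanked by two fully substituted carbons and deactivated by allylic oxygens; the buffered medium spares the ketal.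

Step 14
Reactants: 21 2-[(1R,2R,6R)-6-ethyl-5,5-dimethoxy-1,2-dimethyl-2-(triethylsilyloxy)cyclohex-3-en-1-yl]acetaldehyde
Product: 22 2-[(1R,2R,6R)-6-ethyl-5,5-dimethoxy-1,2-dimethyl-2-(triethylsilyloxy)cyclohex-3-en-1-yl]ethan-1-ol
Conditions: NaBH4, MeOH, 0 °C
Reagents that add atoms: none
Why: Borohydride reduction of the non-enolisable-side aldehyde gives the primary alcohol at C11 without touching ketal, silyl ether or olefin.

Step 15
Reactants: 22 2-[(1R,2R,6R)-6-ethyl-5,5-dimethoxy-1,2-dimethyl-2-(triethylsilyloxy)cyclohex-3-en-1-yl]ethan-1-ol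
Product: 23 2-[(1R,2R,6R)-6-ethyl-5,5-dimethoxy-1,2-dimethyl-2-(triethylsilyloxy)cyclohex-3-en-1-yl]ethyl 4-methylbenzenesulfonate
Conditions: TsCl, Et3N, DMAP (cat.), CH2Cl2, 0 °C → rt
Reagents that add atoms: 4-methylbenzenesulfonyl chloride, Cc1ccc(cc1)S(Cl)(=O)=O
Why: Sulfonylation of the primary alcohol gives the electrophile for the coupling; with the C18 oxygen silylated no tetrahydrofuran can form by internal displacement.

Step 16
Reactants: 11 {[(4S,5R,8S)-9-bromo-5,8-dimethylnon-1-en-4-yl]oxy}(tert-butyl)dimethylsilane; 23 the tosylate of step 15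
Product: 25 tert-butyl{[(4S,5R,8R)-11-[(1R,2R,6R)-6-ethyl-5,5-dimethoxy-1,2-dimethyl-2-(triethylsilyloxy)cyclohex-3-en-1-yl]-5,8-dimethylundec-1-en-4-yl]oxy}dimethylsilane, via Grignard reagent 24 (not isolated)
Conditions: 11, Mg, THF, 40 °C; then 23, Li2CuCl4 (5 mol %), THF, −78 °C → rt
Reagents that add atoms: none
Why: Copper-catalysed cross-coupling of a primary alkyl Grignard reagent with a primary tosylate forms C10–C11 directly at the sp3 level, so no olefin has to be reduced next to the ring and terminal alkenes; ketal, silyl ethers and stereocentres are inert.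

Step 17
Reactants: 25 the coupled diene of step 16
Product: 27 (3S,4R,7R)-3-[(tert-butyldimethylsilyl)oxy]-10-[(1R,2R,6R)-6-ethyl-5,5-dimethoxy-1,2-dimethyl-2-(triethylsilyloxy)cyclohex-3-en-1-yl]-4,7-dimethyldecanal, via vicinal diol 26 (not isolated)
Conditions: OsO4 (cat.), NaIO4, 2,6-lutidine, dioxane/H2O, rt
Reagents that add atoms: osmium tetroxide (catalytic oxygen carrier), O=[Os](=O)(=O)=O; sodium periodate, [Na+].[O-]I(=O)(=O)=O
Why: A second Lemieux–Johnson cleavage, selective for the terminal olefin for the same steric and electronic reasons as in step 13, unveils C3 as the aldehyde.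

Step 18
Reactants: 28 (4S)-4-benzyl-1,3-oxazolidin-2-one; 29 butanoyl chloride
Product: 30 (4S)-4-benzyl-3-butanoyl-1,3-oxazolidin-2-one
Conditions: n-BuLi, THF, −78 °C; then 29, −78 → 0 °C
Reagents that add atoms: none
Why: N-Acylation of the lithiated oxazolidinone gives the imide that carries C1, C2 and the ethyl branch.

Step 19
Reactants: 30 (4S)-4-benzyl-3-butanoyl-1,3-oxazolidin-2-one; 27 the aldehyde of step 17
Product: 32 (4S)-4-benzyl-3-[(2S,3R,5S,6R,9R)-5-[(tert-butyldimethylsilyl)oxy]-2-ethyl-12-[(1R,2R,6R)-6-ethyl-5,5-dimethoxy-1,2-dimethyl-2-(triethylsilyloxy)cyclohex-3-en-1-yl]-3-hydroxy-6,9-dimethyldodecanoyl]-1,3-oxazolidin-2-one, via Z-boron enolate 31 (not isolated)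
Conditions: 30 (slight excess over boron reagent), Bu2BOTf, i-Pr2NEt, CH2Cl2, −78 → 0 °C; 27, −78 → 0 °C; pH 7 buffer, MeOH, 30 % H2O2, 0 °C
Reagents that add atoms: none
Why: The Evans syn-aldol reaction of the Z-boron enolate through a Zimmerman–Traxler transition state sets C2 and C3 together under auxiliary control (2,3-syn, the 2R,3R pair of the target), and keeping the imide in excess leaves no free boron triflate to attack the ketal.

Step 20
Reactants: 32 the aldol adduct of step 19
Product: 33 (2R,3R,5S,6R,9R)-5-[(tert-butyldimethylsilyl)oxy]-2-ethyl-12-[(1R,2R,6R)-6-ethyl-5,5-dimethoxy-1,2-dimethyl-2-(triethylsilyloxy)cyclohex-3-en-1-yl]-6,9-dimethyldodecane-1,3-diol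
Conditions: LiBH4, MeOH (1 equiv), THF, 0 °C
Reagents that add atoms: none
Why: Reductive cleavage of the N-acyl oxazolidinone turns C1 into the primary alcohol and releases the auxiliary without epimerising C2.

Step 21
Reactants: 33 the diol of step 20
Product: 34 (4R,5R,6R)-6-ethyl-5-[(4R,7R,8S,10R,11R)-11-ethyl-8,10,12-trihydroxy-4,7-dimethyldodecyl]-4-hydroxy-4,5-dimethylcyclohex-2-en-1-one (CNP0104178.2)
Conditions: HF (48 % aq.), MeCN/H2O, 0 °C → rt
Reagents that add atoms: water, O
Why: Acidic global deprotection removes both silyl ethers and hydrolyses the allylic dimethyl ketal through an oxocarbenium ion that water captures, which should unmask the γ-hydroxy enone under conditions too mild to enolise C14.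

**Compound list**

1 | (2E,4E)-hexa-2,4-diene | C/C=C/C=C/C | starting material
2 | ethylene | C=C | starting material
3 | cis-3,6-dimethylcyclohex-1-ene (meso, 3R,6S) | C[C@H]1C=C[C@@H](C)CC1 | intermediate
4 | cis-2,5-dimethyl-7,8,9-trioxabicyclo[4.2.1]nonane (secondary ozonide, both orientations of the peroxide bridge, formed in the flask) | C[C@@H]1CC[C@H](C)C2OOC1O2 | intermediate
5 | meso-(2R,5S)-2,5-dimethylhexane-1,6-diol | OC[C@H](C)CC[C@H](C)CO | intermediate
6 | (2S,5R)-6-hydroxy-2,5-dimethylhexyl acetate | OC[C@H](C)CC[C@H](C)COC(C)=O | intermediate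
7 | (2S,5R)-2,5-dimethyl-6-oxohexyl acetate | O=C[C@H](C)CC[C@H](C)COC(C)=O | intermediate
8 | (2S,5R,6S)-6-hydroxy-2,5-dimethylnon-8-en-1-yl acetate | C=CC[C@H](O)[C@H](C)CC[C@H](C)COC(C)=O | intermediate
9 | (2S,5R,6S)-6-[(tert-butyldimethylsilyl)oxy]-2,5-dimethylnon-8-en-1-yl acetate | C=CC[C@H](O[Si](C)(C)C(C)(C)C)[C@H](C)CC[C@H](C)COC(C)=O | intermediate
10 | (2S,5R,6S)-6-[(tert-butyldimethylsilyl)oxy]-2,5-dimethylnon-8-en-1-ol | C=CC[C@H](O[Si](C)(C)C(C)(C)C)[C@H](C)CC[C@H](C)CO | intermediate
11 | {[(4S,5R,8S)-9-bromo-5,8-dimethylnon-1-en-4-yl]oxy}(tert-butyl)dimethylsilane | C=CC[C@H](O[Si](C)(C)C(C)(C)C)[C@H](C)CC[C@H](C)CBr | intermediate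
12 | 4,4-dimethoxycyclohexa-2,5-dien-1-one | COC1(OC)C=CC(=O)C=C1 | starting material
13 | (5R)-5-ethyl-4,4-dimethoxycyclohex-2-en-1-one | O=C1C=CC(OC)(OC)[C@H](CC)C1 | intermediate
14 | lithium (3R)-3-ethyl-4,4-dimethoxycyclohexa-1,5-dien-1-olate (formed in the flask) | [Li]OC1=C[C@@H](CC)C(OC)(OC)C=C1 | intermediate
15 | (5R,6R)-5-ethyl-4,4-dimethoxy-6-methylcyclohex-2-en-1-one (trans, major epimer) | C[C@@H]1[C@@H](CC)C(OC)(OC)C=CC1=O | intermediate
16 | lithium (3R)-3-ethyl-4,4-dimethoxy-2-methylcyclohexa-1,5-dien-1-olate (formed in the flask) | [Li]OC1=C(C)[C@@H](CC)C(OC)(OC)C=C1 | intermediate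
17 | (5R,6R)-5-ethyl-4,4-dimethoxy-6-methyl-6-(prop-2-en-1-yl)cyclohex-2-en-1-one | C=CC[C@]1(C)[C@@H](CC)C(OC)(OC)C=CC1=O | intermediate
18 | lithium (1R,5R,6R)-5-ethyl-4,4-dimethoxy-1,6-dimethyl-6-(prop-2-en-1-yl)cyclohex-2-en-1-olate (formed in the flask) | C=CC[C@]1(C)[C@@H](CC)C(OC)(OC)C=C[C@@]1(C)O[Li] | intermediate
19 | triethyl{[(1R,5R,6R)-5-ethyl-4,4-dimethoxy-1,6-dimethyl-6-(prop-2-en-1-yl)cyclohex-2-en-1-yl]oxy}silane | C=CC[C@]1(C)[C@@H](CC)C(OC)(OC)C=C[C@@]1(C)O[Si](CC)(CC)CC | intermediate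
20 | 3-[(1R,2R,6R)-6-ethyl-5,5-dimethoxy-1,2-dimethyl-2-(triethylsilyloxy)cyclohex-3-en-1-yl]propane-1,2-diol (both C2 epimers, formed in the flask) | OCC(O)C[C@]1(C)[C@@H](CC)C(OC)(OC)C=C[C@@]1(C)O[Si](CC)(CC)CC | intermediate
21 | 2-[(1R,2R,6R)-6-ethyl-5,5-dimethoxy-1,2-dimethyl-2-(triethylsilyloxy)cyclohex-3-en-1-yl]acetaldehyde | O=CC[C@]1(C)[C@@H](CC)C(OC)(OC)C=C[C@@]1(C)O[Si](CC)(CC)CC | intermediate
22 | 2-[(1R,2R,6R)-6-ethyl-5,5-dimethoxy-1,2-dimethyl-2-(triethylsilyloxy)cyclohex-3-en-1-yl]ethan-1-ol | OCC[C@]1(C)[C@@H](CC)C(OC)(OC)C=C[C@@]1(C)O[Si](CC)(CC)CC | intermediate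
23 | 2-[(1R,2R,6R)-6-ethyl-5,5-dimethoxy-1,2-dimethyl-2-(triethylsilyloxy)cyclohex-3-en-1-yl]ethyl 4-methylbenzenesulfonate | Cc2ccc(cc2)S(=O)(=O)OCC[C@]1(C)[C@@H](CC)C(OC)(OC)C=C[C@@]1(C)O[Si](CC)(CC)CC | intermediate
24 | [(2S,5R,6S)-6-[(tert-butyldimethylsilyl)oxy]-2,5-dimethylnon-8-en-1-yl]magnesium bromide (formed in the flask) | C=CC[C@H](O[Si](C)(C)C(C)(C)C)[C@H](C)CC[C@H](C)C[Mg]Br | intermediate
25 | tert-butyl{[(4S,5R,8R)-11-[(1R,2R,6R)-6-ethyl-5,5-dimethoxy-1,2-dimethyl-2-(triethylsilyloxy)cyclohex-3-en-1-yl]-5,8-dimethylundec-1-en-4-yl]oxy}dimethylsilane | C=CC[C@H](O[Si](C)(C)C(C)(C)C)[C@H](C)CC[C@H](C)CCC[C@]1(C)[C@@H](CC)C(OC)(OC)C=C[C@@]1(C)O[Si](CC)(CC)CC | intermediate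
26 | (4S,5R,8R)-4-[(tert-butyldimethylsilyl)oxy]-11-[(1R,2R,6R)-6-ethyl-5,5-dimethoxy-1,2-dimethyl-2-(triethylsilyloxy)cyclohex-3-en-1-yl]-5,8-dimethylundecane-1,2-diol (both C2 epimers, formed in the flask) | OCC(O)C[C@H](O[Si](C)(C)C(C)(C)C)[C@H](C)CC[C@H](C)CCC[C@]1(C)[C@@H](CC)C(OC)(OC)C=C[C@@]1(C)O[Si](CC)(CC)CC | intermediate
27 | (3S,4R,7R)-3-[(tert-butyldimethylsilyl)oxy]-10-[(1R,2R,6R)-6-ethyl-5,5-dimethoxy-1,2-dimethyl-2-(triethylsilyloxy)cyclohex-3-en-1-yl]-4,7-dimethyldecanal | O=CC[C@H](O[Si](C)(C)C(C)(C)C)[C@H](C)CC[C@H](C)CCC[C@]1(C)[C@@H](CC)C(OC)(OC)C=C[C@@]1(C)O[Si](CC)(CC)CC | intermediate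
28 | (4S)-4-benzyl-1,3-oxazolidin-2-one | O=C1OC[C@H](Cc2ccccc2)N1 | starting material
29 | butanoyl chloride | CCCC(Cl)=O | starting material
30 | (4S)-4-benzyl-3-butanoyl-1,3-oxazolidin-2-one | CCCC(=O)N1[C@@H](Cc2ccccc2)COC1=O | intermediate
31 | dibutyl{[(1Z)-1-[(4S)-4-benzyl-2-oxo-1,3-oxazolidin-3-yl]but-1-en-1-yl]oxy}borane (formed in the flask) | CC/C=C(\OB(CCCC)CCCC)N1[C@@H](Cc2ccccc2)COC1=O | intermediate
32 | (4S)-4-benzyl-3-[(2S,3R,5S,6R,9R)-5-[(tert-butyldimethylsilyl)oxy]-2-ethyl-12-[(1R,2R,6R)-6-ethyl-5,5-dimethoxy-1,2-dimethyl-2-(triethylsilyloxy)cyclohex-3-en-1-yl]-3-hydroxy-6,9-dimethyldodecanoyl]-1,3-oxazolidin-2-one | CC[C@H](C(=O)N2[C@@H](Cc3ccccc3)COC2=O)[C@H](O)C[C@H](O[Si](C)(C)C(C)(C)C)[C@H](C)CC[C@H](C)CCC[C@]1(C)[C@@H](CC)C(OC)(OC)C=C[C@@]1(C)O[Si](CC)(CC)CC | intermediate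
33 | (2R,3R,5S,6R,9R)-5-[(tert-butyldimethylsilyl)oxy]-2-ethyl-12-[(1R,2R,6R)-6-ethyl-5,5-dimethoxy-1,2-dimethyl-2-(triethylsilyloxy)cyclohex-3-en-1-yl]-6,9-dimethyldodecane-1,3-diol | CC[C@H](CO)[C@H](O)C[C@H](O[Si](C)(C)C(C)(C)C)[C@H](C)CC[C@H](C)CCC[C@]1(C)[C@@H](CC)C(OC)(OC)C=C[C@@]1(C)O[Si](CC)(CC)CC | intermediate
34 | (4R,5R,6R)-6-ethyl-5-[(4R,7R,8S,10R,11R)-11-ethyl-8,10,12-trihydroxy-4,7-dimethyldodecyl]-4-hydroxy-4,5-dimethylcyclohex-2-en-1-one | CC[C@H](CO)[C@H](O)C[C@H](O)[C@H](C)CC[C@H](C)CCC[C@]1(C)[C@@H](CC)C(=O)C=C[C@@]1(C)O | target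

**Step count and risks**

Total: 21 steps. Longest linear sequence: 13 steps (steps 1–8, 16, 17, 19, 20, 21); the ring branch (steps 9–15) joins at step 16 and the imide (step 18) at step 19.

Steps most likely to fail:

Step 1 – sluggish cycloaddition with unactivated ethylene, with diene oligomerisation competing at the temperature and pressure needed. The fallback keeps the same two bonds and the same ring but uses an activated ethylene equivalent. It sets out from 1: heating with phenyl vinyl sulfone (toluene, 120 °C) should give [(cis-2,5-dimethylcyclohex-3-en-1-yl)sulfonyl]benzene F1 as a racemic mixture of sulfonyl epimers, still with the methyl groups cis. Reductive desulfonylation (Na/Hg, Na2HPO4, MeOH) then removes the activating group and the route is rejoined at 3.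

Step 3 – incomplete discrimination between the two enantiotopic hydroxymethyl ends (the reacting oxygen is two bonds from one stereocentre and the other is remote), which would lower the enantiomeric purity of every later chain compound. The fallback replaces enzymatic selection by a covalent chiral auxiliary and separation. It sets out from 5: mono-esterification with (S)-2-methoxy-2-phenylacetic acid (DCC, DMAP) gives two diastereomeric monoesters that are separated by chromatography; the wrong one is saponified back to 5. The isomer esterified on the C10 oxygen, (2S,5R)-6-hydroxy-2,5-dimethylhexyl (2S)-2-methoxy-2-phenylacetate F2, takes the place of 6. Under the conditions of steps 4–6 it gives in turn (2S,5R)-2,5-dimethyl-6-oxohexyl (2S)-2-methoxy-2-phenylacetate F3, (2S,5R,6S)-6-hydroxy-2,5-dimethylnon-8-en-1-yl (2S)-2-methoxy-2-phenylacetate F4 and (2S,5R,6S)-6-[(tert-butyldimethylsilyl)oxy]-2,5-dimethylnon-8-en-1-yl (2S)-2-methoxy-2-phenylacetate F5. The K2CO3/MeOH conditions of step 7 then remove the mandelate and the route is rejoined at 10.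

Step 12 – poor or inverted facial selectivity in the addition of methyllithium to the C18 carbonyl, which is flanked by a quaternary carbon whose two substituents differ little in size. The fallback, meant for the case that the nucleophile prefers the face syn to ethyl, brings in the carbon first and the oxygen second, which inverts the outcome at C18. It sets out from 17: methylenation (Ph3P=CH2, THF, or the Tebbe reagent) gives (4R,5R)-4-ethyl-3,3-dimethoxy-5-methyl-6-methylidene-5-(prop-2-en-1-yl)cyclohex-1-ene F6. Buffered mCPBA should epoxidise the 1,1-disubstituted exocyclic olefin, the most nucleophilic of the three, from the face the methyl nucleophile would have used, giving (3R,7R,8R)-7-ethyl-6,6-dimethoxy-8-methyl-8-(prop-2-en-1-yl)-1-oxaspiro[2.5]oct-4-ene F7. LiEt3BH opens the epoxide at its primary carbon to (1R,5R,6R)-5-ethyl-4,4-dimethoxy-1,6-dimethyl-6-(prop-2-en-1-yl)cyclohex-2-en-1-ol F8, and silylation (KHMDS, TESCl, THF) rejoins the route at 19.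

Further compounds
F1 | step 1 | [(cis-2,5-dimethylcyclohex-3-en-1-yl)sulfonyl]benzene (racemic, sulfonyl epimers) | C[C@H]1C=C[C@@H](C)C(S(=O)(=O)c2ccccc2)C1
F2 | step 3 | (2S,5R)-6-hydroxy-2,5-dimethylhexyl (2S)-2-methoxy-2-phenylacetate | OC[C@H](C)CC[C@H](C)COC(=O)[C@@H](OC)c1ccccc1
F3 | step 3 | (2S,5R)-2,5-dimethyl-6-oxohexyl (2S)-2-methoxy-2-phenylacetate | O=C[C@H](C)CC[C@H](C)COC(=O)[C@@H](OC)c1ccccc1
F4 | step 3 | (2S,5R,6S)-6-hydroxy-2,5-dimethylnon-8-en-1-yl (2S)-2-methoxy-2-phenylacetate | C=CC[C@H](O)[C@H](C)CC[C@H](C)COC(=O)[C@@H](OC)c1ccccc1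
F5 | step 3 | (2S,5R,6S)-6-[(tert-butyldimethylsilyl)oxy]-2,5-dimethylnon-8-en-1-yl (2S)-2-methoxy-2-phenylacetate | C=CC[C@H](O[Si](C)(C)C(C)(C)C)[C@H](C)CC[C@H](C)COC(=O)[C@@H](OC)c1ccccc1
F6 | step 12 | (4R,5R)-4-ethyl-3,3-dimethoxy-5-methyl-6-methylidene-5-(prop-2-en-1-yl)cyclohex-1-ene | C=CC[C@]1(C)[C@@H](CC)C(OC)(OC)C=CC1=C
F7 | step 12 | (3R,7R,8R)-7-ethyl-6,6-dimethoxy-8-methyl-8-(prop-2-en-1-yl)-1-oxaspiro[2.5]oct-4-ene | C=CC[C@]1(C)[C@@H](CC)C(OC)(OC)C=C[C@]12CO2
F8 | step 12 | (1R,5R,6R)-5-ethyl-4,4-dimethoxy-1,6-dimethyl-6-(prop-2-en-1-yl)cyclohex-2-en-1-ol | C=CC[C@]1(C)[C@@H](CC)C(OC)(OC)C=C[C@@]1(C)O
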